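**Two lifetimes.** The blue run gave me the two times I needed for these flasks.

| setting | ochre | blue | south-west | north-east | south | north-west | north |
|---|---|---|---|---|---|---|---|
| starting material | 0.066 M | 0.066 M | 0.066 M | 0.066 M | 0.066 M | 0.066 M | 0.066 M |
| reagent | 0.028 M | 0.18 M | 0.0250 M | 0.0400 M | 0.0600 M | 0.0800 M | 0.120 M |
| initiator | 3.3 mM | 3.3 mM | 3.3 mM | 3.3 mM | 3.3 mM | 3.3 mM | 3.3 mM |
| remark | run made earlier | run made earlier |  |  |  |  |  |
| time |  |  | 20 min | 20 min | 20 min | 20 min | 20 min |

| run | time / min | target / % | starting material / % |
|---|---|---|---|
| ochre | 1.00 | 6 | 97 |
| ochre | 1.50 | 5 | 94 |
| ochre | 2.50 | 5 | 95 |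
| ochre | 4.00 | 6 | 93 |
| ochre | 6.00 | 4 | 85 |
| ochre | 10.0 | 7 | 82 |
| ochre | 15.0 | 5 | 75 |
| blue | 0.833 | 14 | 83 |
| blue | 2.00 | 24 | 70 |
| blue | 4.00 | 41 | 41 |
| blue | 6.00 | 47 | 21 |
| blue | 8.00 | 50 | 0 |
| blue | 12.0 | 22 | 1 |
| blue | 15.0 | 12 | 1 |

(scatter of a reading: 2 percentage points)

- percentages count the starting material that a species holds: one ended chains counts as two
- what may be going on: initiator -> 2 initiating radical; 2 first chain carrier -> ended chains; reagent + first chain carrier -> target + second chain carrier; starting material + initiating radical -> capped initiator + first chain carrier; starting material + second chain carrier -> by-product + first chain carrier; target -> over-reaction product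
- "hardly changes" means that all values lie within two and a half points (for a concentration: within two and a half percent of the largest)

- amount of target at the end, in percent of the starting material charged for south-west, north-east, south, north-west, north, in this order
- how that number moves from the first to the last of them (falls all the way / falls, then rises / rises all the way / hardly changes / rises, then falls)

Once blue's starting material read 0 %, its target fell from 50 % to 12 % in 7.00 min, so I read a target lifetime of 4.90 min. By 4.00 min blue's reading showed a loss of 59.0 % of its starting material. The two proposed chain steps together spend one reagent per starting material, so I counted blue's loss as reagent lost too. Taking the reagent as decaying pseudo-first-order was my assumption, and it gave a lifetime of 16.4 min. As a test on another flask, that lifetime gave ochre a loss of 25.4 % at 15.0 min, and ochre read 25.0 %.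

**The ratio.** Target is made as reagent goes, and it lives for less time than the reagent does. The run spans 4.08 target lifetimes, more than one, so I took target at the end to trail the reagent at a constant share. Target lifetime over the difference of the two lifetimes is 0.426, the holding ratio: target held per reagent still present.

**My row.** By my lifetime, north-west spends 85.4 % of the starting material's charge in reagent by 20 min, less than the charge. So the ratio gave me 4.77 % for south-west and 15.3 % for north-west. By the same reckoning north demands more than the charge, so I took starting material as the limiting reagent. I put its end at 13.1 min, after which target decays to 8.55 %.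

**The forecast.** It gave 4.5 %, 7.3 %, 10.9 %, 14.5 % and 9 %, a row that rises, then falls, close to mine but not equal, on this ground: “The rate is instead first order in reagent, with constant radical level”.

**The flasks.** They gave 5.01 %, 8.02 %, 12.0 %, 16.0 % and 10.8 %: rises, then falls. The target's half-life by its own decay alone, 4.1 min in south-west, is shorter than the 20 min of the run.

    initiator → 2 initiating radical (k = 0.0270 /min)
    2 first chain carrier → ended chains (k = 4.00 × 10⁶ /M/s)
    reagent + first chain carrier → target + second chain carrier (k = 1.00 × 10⁵ /M/min)
    starting material + initiating radical → capped initiator + first chain carrier (k = 1.90 × 10⁵ /M/s)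
    starting material + second chain carrier → by-product + first chain carrier (k = 5.30 × 10⁵ /M/min)
    target → over-reaction product (k = 0.170 /min)

**North-west again.** North-west kept 34.4 % of its reagent at 20.0 min. The holding ratio turns this into 17.8 % target, and north-west held 16.0 %.

The readings come from a simulation on assumed constants; scatter was added.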